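## Retrosynthetic overview

1. Target ⇐ hydrogenolysis of nine benzylic ethers ⇐ double galloylation of a 7,4′-diol. The 7-OH comes from sterically controlled C7–H borylation/oxidation of a 7-deoxyflavan, the 4′-OH from a silyl ether.
2. Ring A (C4a, C5–C8, C8a) is carried as a cyclohexanone (C5 ketone masked as a dioxolane) and aromatized late by a redox-neutral dehydration/tautomerization. The 3-OH ⇐ Luche reduction trans to the C2 aryl group.
3. Ring C (O1, C2, C3, C4, C4a, C8a) ⇐ Achmatowicz oxidative ring expansion of the five-membered furan ring (furan O, C3, C4, C4a, C8a) of a 2-furylcarbinol. Enabling feature: C2 carries the ring oxygen O1 and the aryl group next to an oxygenated C3, and C4a/C8a belong to a ring A whose C5 oxygen can be a ketone, so ring C plus C5=O is the retron of a 2-furylcarbinol on 6,7-dihydrobenzofuran-4(5H)-one.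
4. Furylcarbinol ⇐ catalytic asymmetric addition of the C2-zincated furan ketal to the ring-B aldehyde (sets C2).
5. Ring order: furan (purchased, fused to the ring-A precursor) → ring C by ring expansion → ring A aromatized → C7 oxygen → esters.

Key step: step 5

Remarks: Ar = 3-[(4-methoxybenzyl)oxy]-4-[(triisopropylsilyl)oxy]phenyl; PMB = 4-methoxybenzyl; TIPS = triisopropylsilyl; Bn = benzyl; all intermediates carry the flavan numbering of the target. Assumption: the hemiketal carbon C8a of 10, 11 and 12 forms as a mixture of epimers and is left undefined in the SMILES, since it becomes sp2 in step 7.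

## Route

Step 1
Reactants: 1 3,4-dihydroxybenzaldehyde
Product: 2 3-hydroxy-4-[(triisopropylsilyl)oxy]benzaldehyde
Conditions: TIPSCl (1.05 equiv), imidazole, DMF, 0 °C
Reagents that add atoms: chlorotriisopropylsilane, CC(C)[Si](Cl)(C(C)C)C(C)C
Why: Phenol silylation; the 4-hydroxyl, para to the formyl group, is the more acidic phenol and should be silylated first, and the bulky TIPS group should not migrate to O3.

Step 2
Reactants: 2 3-hydroxy-4-[(triisopropylsilyl)oxy]benzaldehyde
Product: 3 3-[(4-methoxybenzyl)oxy]-4-[(triisopropylsilyl)oxy]benzaldehyde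
Conditions: 4-methoxybenzyl alcohol, PPh3, DIAD, THF, 0 °C → rt
Reagents that add atoms: 4-methoxybenzyl alcohol, COc1ccc(CO)cc1
Why: Mitsunobu etherification of the remaining phenol runs under neutral conditions that should leave the neighbouring aryl silyl ether in place.

Step 3
Reactants: 4 6,7-dihydro-1-benzofuran-4(5H)-one
Product: 5 6',7'-dihydro-5'H-spiro[1,3-dioxolane-2,4'-[1]benzofuran]
Conditions: Me3SiOCH2CH2OSiMe3, Me3SiOTf (cat.), CH2Cl2, −78 → −20 °C
Reagents that add atoms: 1,2-bis(trimethylsilyloxy)ethane, C[Si](C)(C)OCCO[Si](C)(C)C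
Why: Ketalization with the bis-silyl ether of ethylene glycol at low temperature tolerates the furan and masks the only carbonyl, which permits furan metalation and later a chemoselective reduction at C3.

Step 4
Reactants: 5 6',7'-dihydro-5'H-spiro[1,3-dioxolane-2,4'-[1]benzofuran]; 3 3-[(4-methoxybenzyl)oxy]-4-[(triisopropylsilyl)oxy]benzaldehyde
Product: 8 (R)-Ar(6',7'-dihydro-5'H-spiro[1,3-dioxolane-2,4'-[1]benzofuran]-2'-yl)methanol, via C2-lithiated furan ketal 6 (not isolated), via ethyl(furyl)zinc reagent 7 (not isolated)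
Conditions: n-BuLi, t-BuOMe, 0 °C → rt; EtZnCl, 0 °C; N,N,N′,N′-tetraethylethylenediamine; (−)-3-exo-morpholinoisoborneol [(−)-MIB, 10 mol %], then 3, 0 °C; aq. NH4Cl
Reagents that add atoms: none
Why: Furan α-lithiation (C2′ is the only free α-position), transmetalation to the mixed ethyl(heteroaryl)zinc and amino-alcohol-catalysed asymmetric heteroarylzinc addition to the aldehyde; the heteroaryl group transfers in preference to ethyl, and (−)-MIB should direct it to the Si face of the aldehyde, which sets the carbinol carbon (the later C2) as R.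

Step 5
Reactants: 8 (R)-Ar(6',7'-dihydro-5'H-spiro[1,3-dioxolane-2,4'-[1]benzofuran]-2'-yl)methanol
Product: 10 (2R)-2-Ar-8a-hydroxy-6,7,8,8a-tetrahydrospiro[chromene-5,2'-[1,3]dioxolan]-3(2H)-one, via cis-ene-dione 9 (not isolated)
Conditions: NBS, NaHCO3, NaOAc, THF/H2O (4:1), 0 °C
Reagents that add atoms: water, O
Why: NBS brominates the trialkyl-substituted furan at an α-carbon, water adds to the resulting oxocarbenium ion and loss of HBr opens the ring to the cis-ene-dione 9, whose carbinol hydroxyl then adds to the C8a ketone, so that the five-membered furan (O, C3, C4, C4a, C8a) is exchanged for the six-membered pyranone ring C (O1, C2, C3, C4, C4a, C8a). The closest known reaction type is the Achmatowicz rearrangement of 2-furylcarbinols with NBS in aqueous THF, also known for 5-alkylfurans, which give 6-alkyl-6-hydroxypyranones. Ring C is closed by 6-exo-trig addition of the hydroxyl oxygen to the ketone carbonyl (hemiketalization). C2 keeps the R configuration of the carbinol because no bond to it is broken, and the hemiketal centre C8a forms as an epimer mixture of no consequence. The step needs chemoselective oxidation of the furan beside two electron-rich benzene rings, a silyl ether and an acid-labile ketal; the furan is by far the most nucleophilic π system, and the NaHCO3/NaOAc buffer should keep the ketal and the doubly activated carbinol from ionizing. In one operation the step should install the O1–C8a bond, the C3 oxygen function and the oxidation level that later lets ring A aromatize without an oxidant.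

Step 6
Reactants: 10 (2R)-2-Ar-8a-hydroxy-6,7,8,8a-tetrahydrospiro[chromene-5,2'-[1,3]dioxolan]-3(2H)-one
Product: 11 (2R,3S)-2-Ar-2,3,6,7,8,8a-hexahydrospiro[chromene-5,2'-[1,3]dioxolane]-3,8a-diol
Conditions: NaBH4, CeCl3·7H2O, MeOH, −78 °C
Reagents that add atoms: none
Why: Luche 1,2-reduction of the only ketone; axial hydride delivery to C3 should give the equatorial alcohol trans to the equatorial C2 aryl group (3S), the usual outcome for 2-substituted 2H-pyran-3(6H)-ones, while the ketal keeps C5 out of the reaction.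

Step 7
Reactants: 11 (2R,3S)-2-Ar-2,3,6,7,8,8a-hexahydrospiro[chromene-5,2'-[1,3]dioxolane]-3,8a-diol
Product: 14 (2R,3S)-2-Ar-3,4-dihydro-2H-chromene-3,5-diol, via enone hemiketal 12 (not isolated), via trienone 13 (not isolated)
Conditions: p-TsOH·H2O (cat.), acetone/H2O (10:1), rt → 40 °C
Reagents that add atoms: water, O
Why: Acid hydrolysis of the allylic dioxolane and dehydration of the hemiketal should give the cross-conjugated alkylidene cyclohexenone 13, which tautomerizes to the phenol (isoaromatization: enolization towards C6, protonation at C4, loss of H7); the sequence is redox-neutral because step 5 already supplied the oxidation level of the arene, and C2 and C3 are not involved.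

Step 8
Reactants: 14 (2R,3S)-2-Ar-3,4-dihydro-2H-chromene-3,5-diol
Product: 15 (2R,3S)-2-Ar-3,5-bis[(4-methoxybenzyl)oxy]chromane
Conditions: NaH, 4-methoxybenzyl chloride, Bu4NI (cat.), DMF, 0 °C → rt
Reagents that add atoms: 4-methoxybenzyl chloride, COc1ccc(CCl)cc1
Why: Williamson etherification of the phenol and the secondary alcohol; PMB is chosen because every C–H of its ring is ortho to a substituent, which keeps it inert in step 9, and because it is removed by hydrogenolysis at the end.

Step 9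
Reactants: 15 (2R,3S)-2-Ar-3,5-bis[(4-methoxybenzyl)oxy]chromane
Product: 17 (2R,3S)-2-Ar-3,5-bis[(4-methoxybenzyl)oxy]chroman-7-ol, via C7 pinacol boronate 16 (not isolated)
Conditions: [Ir(OMe)(cod)]2 (cat.), 4,4′-di-tert-butyl-2,2′-bipyridine, B2pin2, THF, 65 °C; then 30% H2O2, aq. NaOH, 0 °C
Reagents that add atoms: bis(pinacolato)diboron, CC1(C)OB(OC1(C)C)B1OC(C)(C)C(C)(C)O1 (boryl group of 16); hydrogen peroxide, OO (O7 of 17)
Why: Iridium-catalysed arene C–H borylation is sterically controlled, and C7–H is the only aromatic C–H flanked by two hydrogens (C6–H is ortho to the 5-OPMB group, C8–H ortho to O1, all PMB and ring-B C–H bonds are ortho to a substituent); oxidation of the boronate should leave the 7-hydroxyl as the only free phenol.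

Step 10
Reactants: 17 (2R,3S)-2-Ar-3,5-bis[(4-methoxybenzyl)oxy]chroman-7-ol
Product: 18 (2R,3S)-2-{4-hydroxy-3-[(4-methoxybenzyl)oxy]phenyl}-3,5-bis[(4-methoxybenzyl)oxy]chroman-7-ol
Conditions: Bu4NF, AcOH, THF, 0 °C
Reagents that add atoms: none
Why: Fluoride cleavage of the aryl silyl ether; the acetic acid buffer should prevent phenoxide-driven opening of ring C (epimerization at C2).

Step 11
Reactants: 18 (2R,3S)-2-{4-hydroxy-3-[(4-methoxybenzyl)oxy]phenyl}-3,5-bis[(4-methoxybenzyl)oxy]chroman-7-ol; 19 3,4,5-tris(benzyloxy)benzoic acid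
Product: 20 7,4′-bis-O-[3,4,5-tris(benzyloxy)benzoyl] derivative of 18
Conditions: 19 (2.5 equiv), EDC·HCl, DMAP, CH2Cl2, rt
Reagents that add atoms: none
Why: Steglich esterification of the two free phenols; every other oxygen is an ether, so the esters can only form at O7 and O4′.

Step 12
Reactants: 20 7,4′-bis-O-[3,4,5-tris(benzyloxy)benzoyl] derivative of 18
Product: 21 catechin 7,4′-di-O-gallate
Conditions: H2 (1 atm), Pd(OH)2/C, THF/MeOH, rt
Reagents that add atoms: none
Why: Hydrogenolysis of six benzyl and three PMB ethers under neutral conditions should leave the aryl esters and both stereocentres untouched and avoid 4′→3′ acyl migration.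

## Compound list

1 | 3,4-dihydroxybenzaldehyde | O=Cc1ccc(O)c(O)c1 | starting material
2 | 3-hydroxy-4-[(triisopropylsilyl)oxy]benzaldehyde | O=Cc1ccc(O[Si](C(C)C)(C(C)C)C(C)C)c(O)c1 | intermediate
3 | 3-[(4-methoxybenzyl)oxy]-4-[(triisopropylsilyl)oxy]benzaldehyde | O=Cc1ccc(O[Si](C(C)C)(C(C)C)C(C)C)c(OCc2ccc(OC)cc2)c1 | intermediate
4 | 6,7-dihydro-1-benzofuran-4(5H)-one | O=C1CCCc2occc12 | starting material
5 | 6',7'-dihydro-5'H-spiro[1,3-dioxolane-2,4'-[1]benzofuran] | c1cc2c(o1)CCCC21OCCO1 | intermediate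
6 | 2'-lithio derivative of 5 | [Li]c1cc2c(o1)CCCC21OCCO1 | intermediate
7 | ethyl(6',7'-dihydro-5'H-spiro[1,3-dioxolane-2,4'-[1]benzofuran]-2'-yl)zinc | CC[Zn]c1cc2c(o1)CCCC21OCCO1 | intermediate
8 | (R)-Ar(6',7'-dihydro-5'H-spiro[1,3-dioxolane-2,4'-[1]benzofuran]-2'-yl)methanol | O[C@@H](c1cc2c(o1)CCCC21OCCO1)c1ccc(O[Si](C(C)C)(C(C)C)C(C)C)c(OCc2ccc(OC)cc2)c1 | intermediate
9 | 2-[(3R)-3-Ar-3-hydroxy-2-oxopropylidene]-3,3-(ethylenedioxy)cyclohexan-1-one, C3 and C8a carbonyls cis across C4=C4a | O=C1CCCC2(OCCO2)/C1=C/C(=O)[C@H](O)c1ccc(O[Si](C(C)C)(C(C)C)C(C)C)c(OCc2ccc(OC)cc2)c1 | intermediate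
10 | (2R)-2-Ar-8a-hydroxy-6,7,8,8a-tetrahydrospiro[chromene-5,2'-[1,3]dioxolan]-3(2H)-one (8a-epimers) | O=C1C=C2C3(OCCO3)CCCC2(O)O[C@@H]1c1ccc(O[Si](C(C)C)(C(C)C)C(C)C)c(OCc2ccc(OC)cc2)c1 | intermediate
11 | (2R,3S)-2-Ar-2,3,6,7,8,8a-hexahydrospiro[chromene-5,2'-[1,3]dioxolane]-3,8a-diol (8a-epimers) | O[C@H]1C=C2C3(OCCO3)CCCC2(O)O[C@@H]1c1ccc(O[Si](C(C)C)(C(C)C)C(C)C)c(OCc2ccc(OC)cc2)c1 | intermediate
12 | (2R,3S)-2-Ar-3,8a-dihydroxy-2,3,6,7,8,8a-hexahydro-5H-chromen-5-one (8a-epimers) | O[C@H]1C=C2C(=O)CCCC2(O)O[C@@H]1c1ccc(O[Si](C(C)C)(C(C)C)C(C)C)c(OCc2ccc(OC)cc2)c1 | intermediate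
13 | (2R,3S)-2-Ar-3-hydroxy-2,3,6,7-tetrahydro-5H-chromen-5-one | O[C@H]1C=C2C(=O)CCC=C2O[C@@H]1c1ccc(O[Si](C(C)C)(C(C)C)C(C)C)c(OCc2ccc(OC)cc2)c1 | intermediate
14 | (2R,3S)-2-Ar-3,4-dihydro-2H-chromene-3,5-diol | O[C@H]1Cc2c(O)cccc2O[C@@H]1c1ccc(O[Si](C(C)C)(C(C)C)C(C)C)c(OCc2ccc(OC)cc2)c1 | intermediate
15 | (2R,3S)-2-Ar-3,5-bis[(4-methoxybenzyl)oxy]chromane | COc1ccc(CO[C@H]2Cc3c(OCc4ccc(OC)cc4)cccc3O[C@@H]2c2ccc(O[Si](C(C)C)(C(C)C)C(C)C)c(OCc3ccc(OC)cc3)c2)cc1 | intermediate
16 | 7-(4,4,5,5-tetramethyl-1,3,2-dioxaborolan-2-yl) derivative of 15 | COc1ccc(CO[C@H]2Cc3c(OCc4ccc(OC)cc4)cc(B4OC(C)(C)C(C)(C)O4)cc3O[C@@H]2c2ccc(O[Si](C(C)C)(C(C)C)C(C)C)c(OCc3ccc(OC)cc3)c2)cc1 | intermediate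
17 | (2R,3S)-2-Ar-3,5-bis[(4-methoxybenzyl)oxy]chroman-7-ol | COc1ccc(CO[C@H]2Cc3c(OCc4ccc(OC)cc4)cc(O)cc3O[C@@H]2c2ccc(O[Si](C(C)C)(C(C)C)C(C)C)c(OCc3ccc(OC)cc3)c2)cc1 | intermediate
18 | (2R,3S)-2-{4-hydroxy-3-[(4-methoxybenzyl)oxy]phenyl}-3,5-bis[(4-methoxybenzyl)oxy]chroman-7-ol | COc1ccc(CO[C@H]2Cc3c(OCc4ccc(OC)cc4)cc(O)cc3O[C@@H]2c2ccc(O)c(OCc3ccc(OC)cc3)c2)cc1 | intermediate
19 | 3,4,5-tris(benzyloxy)benzoic acid | O=C(O)c1cc(OCc2ccccc2)c(OCc2ccccc2)c(OCc2ccccc2)c1 | starting material
20 | 7,4′-bis-O-[3,4,5-tris(benzyloxy)benzoyl] derivative of 18 | COc1ccc(CO[C@H]2Cc3c(OCc4ccc(OC)cc4)cc(OC(=O)c4cc(OCc5ccccc5)c(OCc5ccccc5)c(OCc5ccccc5)c4)cc3O[C@@H]2c2ccc(OC(=O)c3cc(OCc4ccccc4)c(OCc4ccccc4)c(OCc4ccccc4)c3)c(OCc3ccc(OC)cc3)c2)cc1 | intermediate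
21 | catechin 7,4′-di-O-gallate, (2R,3S) | O=C(Oc1cc(O)c2c(c1)O[C@H](c1ccc(OC(=O)c3cc(O)c(O)c(O)c3)c(O)c1)[C@@H](O)C2)c1cc(O)c(O)c(O)c1 | target

## Step count and risks

Total step count: 12. Longest linear sequence: 11 steps (steps 1, 2, 4–12, from 3,4-dihydroxybenzaldehyde).

Steps most likely to fail:

1. Step 7. Acid-catalysed γ-enolization through C3–H of the 3-hydroxy-enone may compete with enolization towards C6; this would epimerize C3 or divert material to the 3-ketone by redox isomerization, and the allylic 3-hydroxyl may also ionize. The fallback replaces the tautomerization by a reduction/dehydrogenation pair that takes the C4=C4a double bond out of conjugation with C3–H before ring A is aromatized. It sets out from 11: pyridinium p-toluenesulfonate in wet acetone at rt should stop at trienone 13. Conjugate reduction of 13 with [(Ph3P)CuH]6 in benzene should deliver hydride to C4 and give, after protonation, the vinylogous ester (2R,3S)-2-Ar-3-hydroxy-2,3,4,6,7,8-hexahydro-5H-chromen-5-one F1. Treatment with LiN(SiMe3)2 (2.2 equiv) and Me3SiCl in THF at −78 °C should give the 3-O-silylated silyl dienol ether F2. Saegusa–Ito oxidation with Pd(OAc)2 in MeCN, followed by a dilute citric acid work-up, should give the cyclohexadienone that tautomerizes to the phenol, and the fallback comes back to the route at 14.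

2. Step 9. Site selectivity of the C–H borylation may be lost (attack at C8–H ortho to O1 or at PMB C–H bonds ortho to OMe). The fallback uses the sterically more demanding rhodium-catalysed arene C–H silylation. It sets out from 15: [Rh(coe)2OH]2, DTBM-SEGPHOS, HSiMe(OSiMe3)2, cyclohexene, THF, 45 °C should give the C7 arylsilane F3. Tamao–Fleming oxidation (H2O2, KHCO3, Bu4NF, THF/MeOH) should convert the C–Si bond into the phenol and at the same time cleave the TIPS ether, so the fallback comes back to the route at 18.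

3. Step 4. Enantioselectivity may erode through uncatalysed, LiCl-promoted background addition of the furylzinc reagent or through competing ethyl transfer. The fallback sets the configuration by kinetic resolution in the oxidation step. It sets out from 5 and 3: lithiation of 5 with n-BuLi and direct addition to 3 should give the racemic carbinol F4. Sharpless kinetic-resolution conditions [Ti(OiPr)4, D-(−)-diisopropyl tartrate, t-BuOOH, 4 Å molecular sieves, CH2Cl2, −20 °C] should oxidize only the (R)-enantiomer, which undergoes the Achmatowicz rearrangement, and the fallback comes back to the route at 10. The unreacted (S)-carbinol F5 is separated.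

## Further compounds

F1 | step 7 | (2R,3S)-2-Ar-3-hydroxy-2,3,4,6,7,8-hexahydro-5H-chromen-5-one | O[C@H]1CC2=C(CCCC2=O)O[C@@H]1c1ccc(O[Si](C(C)C)(C(C)C)C(C)C)c(OCc2ccc(OC)cc2)c1
F2 | step 7 | (2R,3S)-2-Ar-3,5-bis[(trimethylsilyl)oxy]-3,4,7,8-tetrahydro-2H-chromene | C[Si](C)(C)O[C@H]1CC2=C(CCC=C2O[Si](C)(C)C)O[C@@H]1c1ccc(O[Si](C(C)C)(C(C)C)C(C)C)c(OCc2ccc(OC)cc2)c1
F3 | step 9 | 7-[methylbis(trimethylsilyloxy)silyl] derivative of 15 | COc1ccc(CO[C@H]2Cc3c(OCc4ccc(OC)cc4)cc([Si](C)(O[Si](C)(C)C)O[Si](C)(C)C)cc3O[C@@H]2c2ccc(O[Si](C(C)C)(C(C)C)C(C)C)c(OCc3ccc(OC)cc3)c2)cc1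
F4 | step 4 | racemic Ar(6',7'-dihydro-5'H-spiro[1,3-dioxolane-2,4'-[1]benzofuran]-2'-yl)methanol | OC(c1cc2c(o1)CCCC21OCCO1)c1ccc(O[Si](C(C)C)(C(C)C)C(C)C)c(OCc2ccc(OC)cc2)c1
F5 | step 4 | (S)-Ar(6',7'-dihydro-5'H-spiro[1,3-dioxolane-2,4'-[1]benzofuran]-2'-yl)methanol | O[C@H](c1cc2c(o1)CCCC21OCCO1)c1ccc(O[Si](C(C)C)(C(C)C)C(C)C)c(OCc2ccc(OC)cc2)c1
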